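Per cent of the starting complex charged is the unit of what is asked here, and we turn it upside down, reading a height that falls as a charge rises as a climbing reciprocal, the way a Dixon plot reads a rate.

common to all: starting complex 0.020 M; gas 0.82 mM (held)

|  | leaving ligand | scavenger | remark | time |
|---|---|---|---|---|
| dawn | 0.010 M | 0.024 M (fed, over 20 h) | run made earlier |  |
| spring | 0.040 M | 0.024 M (fed, over 20 h) | run made earlier |  |
| flask | 0.0200 M | 0.0240 M (fed, over 20 h) |  | 40 h |

| run | time / h | complex with one exchanged / % |
|---|---|---|
| dawn | 0.833 | 12.2 |
| dawn | 2.00 | 19.2 |
| dawn | 5.00 | 19.3 |
| dawn | 12.0 | 5.6 |
| dawn | 30.0 | 0 |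
| spring | 0.833 | 8.4 |
| spring | 2.00 | 13.7 |
| spring | 5.00 | 13.8 |
| spring | 12.0 | 5.4 |
| spring | 30.0 | 0.7 |

(readings scatter by 0.3 percentage points)

- at the start none of the gas is in solution
- a reading or a percentage of leaving ligand counts all its forms, free or not

- the moment within 40 h at which there is most complex with one exchanged
- the amount of complex with one exchanged, in percent of the starting complex charged, at that time

Two settings can be turned. By hand, a time limit should not matter once the curve has turned, and in the dawn run the readings at 2.00 h and 5.00 h stand level, 19.2% and 19.3%, so we place the top near their geometric mean, 3.16 h, well inside the limit of 40 h. By hand, more leaving ligand should lower the top without moving it, and the spring run keeps its level pair at the same times, with a mean of 13.8%, lower than the 19.2% of the dawn run.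

We join these two ends by a straight line in the reciprocal, which gives 0.0650 M as a reading of the holding charge, the amount which, added to the leaving ligand charge, gives a sum to which the height is inversely proportional. For the flask this carries the dawn pair to 17.0%, which is the level of the two flanks of the curve and not of its top, so our reckoning expects a height somewhat above that figure, reached near 3.16 h.

The forecast says 17.7% (16.4% to 19%) at 3.3 h (2.6 h to 4.1 h), noting that “the timing barely changes with a fourfold change in leaving ligand”.

The flask reaches its top at 3.22 h, with 18.8%.

    starting complex + incoming ligand → leaving ligand + complex with one exchanged (k = 0.277 M⁻¹ s⁻¹)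
    complex with one exchanged + incoming ligand → leaving ligand + complex with two exchanged (k = 0.436 M⁻¹ s⁻¹)
    complex with two exchanged + incoming ligand → leaving ligand + complex with three exchanged (k = 0.201 M⁻¹ s⁻¹)
    leaving ligand + starting complex ⇌ idle adduct, settled at all times (K = 48.0 M⁻¹)
    scavenger + leaving ligand → scavenged by-product (k = 0.00817 M⁻¹ s⁻¹)
    gas ⇌ incoming ligand, rate k6*(csat - [incoming ligand]) (kL = 0.00193 s⁻¹)
    2 incoming ligand → self-condensation product (k = 0.00319 M⁻¹ s⁻¹)

In the flask after 3.22 h, the idle adduct holds 33.0% of the starting complex charged beside 29.5% as free starting complex, while the second exchange has a rate constant 1.57 times that of the first, a selectivity factor against the complex with one exchanged. Carried by the holding charge from this top to a neighbour charged with 0.0050 M of leaving ligand, the height becomes 22.8%, and that neighbour gives 22.9%.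

The data are simulated for substances that don't exist; noise was put on by code.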